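**Retrosynthetic overview**

1. The Z-styrene is unmasked last by semi-hydrogenation of an aryl alkyne, which is carried through all base and radical steps.
2. Structural feature: numbering the chain from the ester carbonyl (C1), the 1,2-dioxane ring is O1–O2–C3–C4–C5–C6, with C3 a peroxyhemiketal carbon (OH, CH2CO2Me) and C6 a fully substituted peroxy carbon (CH3, C7 chain). Replacing the O–O bridge by a direct C3–C6 bond gives a strained cyclobutanol, and Co(acac)2/O2 exchanges that C–C bond for O2.
3. The cyclobutanol comes from the lithium enolate of methyl acetate and a 2,2,4-trisubstituted cyclobutanone. C4 is installed as 4R by SAMP-hydrazone methylation, because either C4 epimer of the dioxanol can place its methyl equatorial and so C4 cannot be corrected after ring expansion.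
4. The cyclobutanone comes from a methyl ketone and cyclopropyldiphenylsulfonium ylide. The methyl ketone comes from (R)-citronellal (C8 and C6–C11), MeMgBr, and the Grignard reagent of PhC≡C(CH2)3Cl by copper-catalysed sp3–sp3 coupling.
5. Ring order: cyclobutane (step 7) first, then the 1,2-dioxane (step 12), which replaces it.

Key step: step 12

Assumption: the quaternary ring carbon made in step 7 (C6 of the target) is carried as both epimers through compounds 15–24, and 24 also as both carbinol epimers, because both centres are erased in step 12; 24 is drawn as its expected main diastereomer.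

**Route**

Step 1
Reactants: 1 phenylacetylene (ethynylbenzene); 2 1-bromo-3-chloropropane
Product: 4 (5-chloropent-1-yn-1-yl)benzene, via lithium phenylacetylide 3 (not isolated)
Conditions: n-BuLi, THF, −78 °C; then 2, DMPU, −78 °C → rt
Reagents that add atoms: 1-bromo-3-chloropropane (2), ClCCCBr
Why: Acetylide alkylation (SN2) occurs at the more reactive C–Br bond and leaves the chloride for later Grignard formation.

Step 2
Reactants: 5 (R)-citronellal [(3R)-3,7-dimethyloct-6-enal]
Product: 6 (4R)-4,8-dimethylnon-7-en-2-ol (both C2 epimers)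
Conditions: MeMgBr, Et2O, 0 °C; then 1 M HCl, 0 °C
Reagents that add atoms: methylmagnesium bromide, C[Mg]Br
Why: Grignard addition to the aldehyde supplies the future C6 methyl; the new carbinol centre forms as both epimers, which is harmless because it is oxidised in step 6, and the citronellal stereocentre (C8 of the target) is not touched.

Step 3
Reactants: 6
Product: 8 (4R)-4-methylheptane-1,6-diol (both C6 epimers), via secondary ozonide 7 (not isolated)
Conditions: O3, CH2Cl2, −78 °C; then NaBH4, MeOH, −78 °C → rt
Reagents that add atoms: ozone, [O-][O+]=O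
Why: Ozonolysis of the trisubstituted alkene with reductive NaBH4 work-up removes the isopropylidene end and gives the primary alcohol directly.

Step 4
Reactants: 8
Product: 9 (4R)-6-hydroxy-4-methylheptyl 4-methylbenzenesulfonate
Conditions: TsCl (1.05 equiv), pyridine, CH2Cl2, 0 °C
Reagents that add atoms: 4-methylbenzenesulfonyl chloride, Cc1ccc(cc1)S(Cl)(=O)=O
Why: Selective sulfonylation, since the unhindered primary hydroxyl reacts much faster than the secondary one with one equivalent of TsCl at 0 °C.

Step 5
Reactants: 9; 4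
Product: 11 (4R)-4-methyl-12-phenyldodec-11-yn-2-ol (both C2 epimers), via alkynyl Grignard reagent 10 (not isolated)
Conditions: 4, Mg, THF, reflux; then 9, Li2CuCl4 (5 mol %), THF, −78 °C → rt (2.5 equiv of 10); then 1 M HCl
Reagents that add atoms: (5-chloropent-1-yn-1-yl)benzene (4), ClCCCC#Cc1ccccc1
Why: Copper-catalysed coupling of a primary tosylate with an alkyl Grignard reagent (Kochi–Schlosser type); the first equivalent of 10 only deprotonates the hydroxyl, and the conjugated alkyne is inert to the cuprate at low temperature.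

Step 6
Reactants: 11
Product: 12 (4R)-4-methyl-12-phenyldodec-11-yn-2-one
Conditions: Dess–Martin periodinane, CH2Cl2, rt
Reagents that add atoms: none
Why: Dess–Martin oxidation turns the secondary alcohol into the methyl ketone under near-neutral conditions that leave the alkyne and the beta stereocentre alone.

Step 7
Reactants: 12; 13 cyclopropyldiphenylsulfonium tetrafluoroborate
Product: 16 2-methyl-2-[(2R)-2-methyl-10-phenyldec-9-yn-1-yl]cyclobutan-1-one (both epimers at ring C2), via diphenylsulfonium cyclopropylide 14 (not isolated), via oxaspiropentane 15 (not isolated)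
Conditions: 13, KOH (powdered), DMSO, 25 °C; then 1 M aq. HBF4, Et2O, rt
Reagents that add atoms: cyclopropyldiphenylsulfonium tetrafluoroborate (13), F[B-](F)(F)F.C1CC1[S+](c1ccccc1)c1ccccc1
Why: Trost spiroannulation, in which the ylide adds to the ketone and closes to the oxaspiropentane and acid then triggers the strain-driven cyclopropylcarbinyl-to-cyclobutyl shift that places the carbonyl next to the new quaternary carbon; that carbon (C6) forms as both epimers, which is accepted because step 12 erases it.

Step 8
Reactants: 16; 17 SAMP [(S)-1-amino-2-(methoxymethyl)pyrrolidine]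
Product: 18 (S,E)-2-(methoxymethyl)-N-[2-methyl-2-[(2R)-2-methyl-10-phenyldec-9-yn-1-yl]cyclobutylidene]pyrrolidin-1-amine
Conditions: 17, TsOH (cat.), cyclohexane, 60 °C, 4 Å molecular sieves
Reagents that add atoms: SAMP (17), COC[C@@H]1CCCN1N
Why: Hydrazone condensation on the strained, electrophilic cyclobutanone carbonyl, with the pyrrolidine nitrogen expected syn to the unhindered ring CH2.

Step 9
Reactants: 18
Product: 20 (S,E)-N-[(4R)-2,4-dimethyl-2-[(2R)-2-methyl-10-phenyldec-9-yn-1-yl]cyclobutylidene]-2-(methoxymethyl)pyrrolidin-1-amine, via lithium azaenolate 19 (not isolated)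
Conditions: LiN(iPr)2 (1.05 equiv), THF, 0 °C; then MeI, −100 °C → −78 °C
Reagents that add atoms: iodomethane, CI
Why: Enders SAMP-hydrazone alkylation, where deprotonation is possible only at the ring CH2 (C4) and the methoxymethyl-chelated lithium azaenolate is methylated on one face, which by the usual model (the sense that gives (R)-2-methylcyclohexanone from SAMP) should set 4R in both C6 epimers.

Step 10
Reactants: 20
Product: 21 (4R)-2,4-dimethyl-2-[(2R)-2-methyl-10-phenyldec-9-yn-1-yl]cyclobutan-1-one (both epimers at ring C2)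
Conditions: sat. aq. oxalic acid, Et2O, rt
Reagents that add atoms: water, O
Why: Mild two-phase oxalic acid hydrolysis of the hydrazone releases the ketone without epimerising the alpha stereocentre and returns the auxiliary as its oxalate.

Step 11
Reactants: 21; 22 methyl acetate
Product: 24 methyl 2-[(1R,2S,4R)-1-hydroxy-2,4-dimethyl-2-[(2R)-2-methyl-10-phenyldec-9-yn-1-yl]cyclobutyl]acetate, via lithium enolate of methyl acetate 23 (not isolated)
Conditions: LiN(iPr)2, 22, THF, −78 °C; then 21, −78 °C; AcOH, −78 °C
Reagents that add atoms: methyl acetate (22), COC(C)=O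
Why: Aldol-type addition of the ester enolate to the strain-activated cyclobutanone carbonyl should outpace enolisation at −78 °C; attack is expected anti to the C4 methyl, but the new carbinol configuration is irrelevant because this carbon becomes a ketone in step 12.

Step 12
Reactants: 24; 25 dioxygen
Product: 27 methyl 2-[(3S,4R,6S)-3-hydroxy-4,6-dimethyl-6-[(2R)-2-methyl-10-phenyldec-9-yn-1-yl]-1,2-dioxan-3-yl]acetate, via open-chain hydroperoxy ketone 26 (not isolated)
Conditions: Co(acac)2 (10 mol %), O2 (1 atm), MeCN, 40 °C; then chromatographic separation of the C6 epimers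
Reagents that add atoms: dioxygen (25), O=O
Why: Co(acac)2 and O2 should convert the tertiary cyclobutanol into a trivalent cobalt alkoxide that releases the C3 alkoxy radical; strain-driven beta-scission of C3–C6 gives the C3 ketone and the tertiary C6 radical, which captures O2, and the peroxyl radical is reduced to hydroperoxide 26 while the cobalt alkoxide is regenerated. The closest known reaction type is the cobalt-catalysed aerobic ring expansion of cyclobutanols to 1,2-dioxan-3-ols. The 1,2-dioxane ring closes by 6-exo-trig addition of the hydroperoxide oxygen to the C3 carbonyl (peroxyhemiketalisation). C3 is set thermodynamically through reversible ring-chain tautomerism, with OH axial (anomeric effect) and CH2CO2Me equatorial, trans to the equatorial C4 methyl, which is the 3S arrangement; C6 is not controlled because O2 meets a planar acyclic radical, so both C6 epimers are expected and the 6S isomer is taken by chromatography. The step needs cleavage of C3–C6 and not of C3–C4 or the exocyclic C3–C2 bond, which the tertiary radical and the release of ring strain secure, and it needs the alkyne and C4 to stay untouched, which the absence of a hydride source and the neutral medium secure.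

Step 13
Reactants: 27
Product: 28 methyl 2-[(3S,4R,6S)-3-hydroxy-4,6-dimethyl-6-[(2R,9Z)-2-methyl-10-phenyldec-9-en-1-yl]-1,2-dioxan-3-yl]acetate (target)
Conditions: H2 (1 atm), Pd/CaCO3 poisoned with Pb(OAc)2, quinoline, EtOAc, 0 °C, stopped after one equivalent of H2
Reagents that add atoms: none
Why: Lindlar semi-hydrogenation delivers H2 syn to the aryl alkyne on the lead-poisoned palladium surface to give the Z-styrene, and the poisoned catalyst with quinoline at 0 °C is expected to spare the O–O bond.

**Compound list**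

1 | phenylacetylene (ethynylbenzene) | C#Cc1ccccc1 | starting material
2 | 1-bromo-3-chloropropane | ClCCCBr | starting material
3 | lithium phenylacetylide | [Li]C#Cc1ccccc1 | intermediate
4 | (5-chloropent-1-yn-1-yl)benzene | ClCCCC#Cc1ccccc1 | intermediate
5 | (R)-citronellal, (3R)-3,7-dimethyloct-6-enal | C[C@H](CCC=C(C)C)CC=O | starting material
6 | (4R)-4,8-dimethylnon-7-en-2-ol (both C2 epimers) | CC(O)C[C@H](C)CCC=C(C)C | intermediate
7 | 5-[(3R)-5-hydroxy-3-methylhexyl]-3,3-dimethyl-1,2,4-trioxolane (secondary ozonide) | CC(O)C[C@H](C)CCC1OOC(C)(C)O1 | intermediate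
8 | (4R)-4-methylheptane-1,6-diol (both C6 epimers) | CC(O)C[C@H](C)CCCO | intermediate
9 | (4R)-6-hydroxy-4-methylheptyl 4-methylbenzenesulfonate | CC(O)C[C@H](C)CCCOS(=O)(=O)c1ccc(C)cc1 | intermediate
10 | chlorido(5-phenylpent-4-yn-1-yl)magnesium | Cl[Mg]CCCC#Cc1ccccc1 | intermediate
11 | (4R)-4-methyl-12-phenyldodec-11-yn-2-ol (both C2 epimers) | CC(O)C[C@H](C)CCCCCCC#Cc1ccccc1 | intermediate
12 | (4R)-4-methyl-12-phenyldodec-11-yn-2-one | CC(=O)C[C@H](C)CCCCCCC#Cc1ccccc1 | intermediate
13 | cyclopropyldiphenylsulfonium tetrafluoroborate | F[B-](F)(F)F.C1CC1[S+](c1ccccc1)c1ccccc1 | starting material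
14 | diphenylsulfonium cyclopropylide | [C-]1(CC1)[S+](c1ccccc1)c1ccccc1 | intermediate
15 | 2-methyl-2-[(2R)-2-methyl-10-phenyldec-9-yn-1-yl]-1-oxaspiro[2.2]pentane (both C2 epimers) | CC1(C[C@H](C)CCCCCCC#Cc2ccccc2)OC12CC2 | intermediate
16 | 2-methyl-2-[(2R)-2-methyl-10-phenyldec-9-yn-1-yl]cyclobutan-1-one (both C2 epimers) | O=C1CCC1(C)C[C@H](C)CCCCCCC#Cc1ccccc1 | intermediate
17 | SAMP, (S)-1-amino-2-(methoxymethyl)pyrrolidine | COC[C@@H]1CCCN1N | starting material
18 | SAMP hydrazone of 16, pyrrolidine nitrogen syn to the ring CH2 (E) | COC[C@@H]1CCCN1/N=C1\CCC1(C)C[C@H](C)CCCCCCC#Cc1ccccc1 | intermediate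
19 | lithium azaenolate of 18 (N-lithio ene-hydrazine, ring C1=C4) | COC[C@@H]1CCCN1N([Li])C1=CCC1(C)C[C@H](C)CCCCCCC#Cc1ccccc1 | intermediate
20 | SAMP hydrazone of 21, (4R) at the new methyl-bearing carbon | COC[C@@H]1CCCN1/N=C1\[C@H](C)CC1(C)C[C@H](C)CCCCCCC#Cc1ccccc1 | intermediate
21 | (4R)-2,4-dimethyl-2-[(2R)-2-methyl-10-phenyldec-9-yn-1-yl]cyclobutan-1-one (both C2 epimers) | O=C1[C@H](C)CC1(C)C[C@H](C)CCCCCCC#Cc1ccccc1 | intermediate
22 | methyl acetate | COC(C)=O | starting material
23 | lithium enolate of methyl acetate (lithium 1-methoxyethen-1-olate) | [Li]OC(=C)OC | intermediate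
24 | methyl 2-[(1R,2S,4R)-1-hydroxy-2,4-dimethyl-2-[(2R)-2-methyl-10-phenyldec-9-yn-1-yl]cyclobutyl]acetate (drawn diastereomer; its C1 and C2 epimers are carried along) | COC(=O)C[C@@]1(O)[C@H](C)C[C@]1(C)C[C@H](C)CCCCCCC#Cc2ccccc2 | intermediate (key-step precursor)
25 | dioxygen | O=O | starting material
26 | methyl (4R,6S,8R)-6-hydroperoxy-4,6,8-trimethyl-3-oxo-16-phenylhexadec-15-ynoate | COC(=O)CC(=O)[C@H](C)C[C@@](C)(OO)C[C@H](C)CCCCCCC#Cc1ccccc1 | intermediate
27 | methyl 2-[(3S,4R,6S)-3-hydroxy-4,6-dimethyl-6-[(2R)-2-methyl-10-phenyldec-9-yn-1-yl]-1,2-dioxan-3-yl]acetate | COC(=O)C[C@]1(O)OO[C@@](C)(C[C@H](C)CCCCCCC#Cc2ccccc2)C[C@H]1C | intermediate (key-step product)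
28 | methyl 2-[(3S,4R,6S)-3-hydroxy-4,6-dimethyl-6-[(2R,9Z)-2-methyl-10-phenyldec-9-en-1-yl]-1,2-dioxan-3-yl]acetate | COC(=O)C[C@]1(O)OO[C@@](C)(C[C@H](C)CCCCCC/C=C\c2ccccc2)C[C@H]1C | target

**Step count**

Total steps: 13. Longest linear sequence: 12 (steps 2–13 from (R)-citronellal); step 1 is a one-step side branch.

**Steps most likely to fail**

Step 12. The ring expansion may suffer from competing beta-scission along C3–C4, from sequestration of cobalt by chelation to the ring-opened beta-keto ester, or from enolisation of the open-chain ketone that erodes C4; unselective O2 capture at C6 is inherent. The fallback builds the same hydroperoxide from an acyclic alkene by known chemistry; it sets out from 12 and comes back at 27.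
- Kinetic deprotonation of 12 at its methyl group (LiN(iPr)2, THF, −78 °C) and trapping with PhNTf2 should give (4R)-4-methyl-12-phenyldodec-1-en-11-yn-2-yl trifluoromethanesulfonate F1.
- Negishi coupling of F1 (Pd(PPh3)4, THF/DMA) with bromo[(2S)-3-methoxy-2-methyl-3-oxopropyl]zinc F2, made from commercial methyl (S)-3-bromo-2-methylpropanoate and Zn dust, should give methyl (2R,6R)-2,6-dimethyl-4-methylidene-14-phenyltetradec-13-ynoate F3. C4 of the target then comes from the chiral pool.
- Crossed Claisen condensation of F3 with excess 23 should give methyl (4R,8R)-4,8-dimethyl-6-methylidene-3-oxo-16-phenylhexadec-15-ynoate F4.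
- Mukaiyama–Isayama hydroperoxysilylation of F4 (Co(thd)2 with thd = 2,2,6,6-tetramethylheptane-3,5-dionate, O2, Et3SiH, 1,2-dichloroethane) places the peroxide at the more substituted C6 and should give methyl (4R,6S,8R)-4,6,8-trimethyl-3-oxo-16-phenyl-6-[(triethylsilyl)peroxy]hexadec-15-ynoate F5 together with its C6 epimer.
- HF·pyridine in THF frees hydroperoxide 26, which closes to 27; the same chromatographic separation of C6 epimers follows.

Step 13. Hydrogenolysis of the O–O bond of the peroxyhemiketal, or reduction past the alkene, may compete on the palladium surface. The fallback reverses the order of reduction and peroxide formation; it sets out from 24 and comes back at 28.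
- Semi-hydrogenation of 24 with the same poisoned catalyst, where no peroxide is present, should give methyl 2-[(1R,2S,4R)-1-hydroxy-2,4-dimethyl-2-[(2R,9Z)-2-methyl-10-phenyldec-9-en-1-yl]cyclobutyl]acetate F6.
- The Co(acac)2/O2 ring expansion of F6 passes through methyl (4R,6S,8R,15Z)-6-hydroperoxy-4,6,8-trimethyl-3-oxo-16-phenylhexadec-15-enoate F7 and should deliver 28 directly after separation from its C6 epimer.
- The cost is exposure of the Z-styrene to peroxyl radicals, which are expected to add to it only slowly.

Step 9. Facial selectivity of the azaenolate methylation may be poor on the strained ring beside the quaternary carbon, or azaenolate formation may be incomplete, leaving C4 as a mixture. The fallback drops auxiliary control and defers the resolution to the dioxanol stage; it sets out from 16 and comes back at 21.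
- Direct enolate methylation of 16 (LiN(iPr)2, THF, −78 °C; MeI) should give 21 together with its C4 epimer (4S)-2,4-dimethyl-2-[(2R)-2-methyl-10-phenyldec-9-yn-1-yl]cyclobutan-1-one F8.
- The mixture is taken through steps 11 and 12. The 4S material passes through the cyclobutanols methyl 2-[(4S)-1-hydroxy-2,4-dimethyl-2-[(2R)-2-methyl-10-phenyldec-9-yn-1-yl]cyclobutyl]acetate F9.
- It ends as methyl 2-[(3R,4S,6R)-3-hydroxy-4,6-dimethyl-6-[(2R)-2-methyl-10-phenyldec-9-yn-1-yl]-1,2-dioxan-3-yl]acetate F10 and methyl 2-[(3R,4S,6S)-3-hydroxy-4,6-dimethyl-6-[(2R)-2-methyl-10-phenyldec-9-yn-1-yl]-1,2-dioxan-3-yl]acetate F11.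
- F10 and F11 are removed together with the C6 epimer of 27 by preparative HPLC. This separation is harder than in the main route, because F10 differs from 27 only in the relation of the ring to C8.

Further compounds
F1 | step 12 | (4R)-4-methyl-12-phenyldodec-1-en-11-yn-2-yl trifluoromethanesulfonate | C=C(OS(=O)(=O)C(F)(F)F)C[C@H](C)CCCCCCC#Cc1ccccc1
F2 | step 12 | bromo[(2S)-3-methoxy-2-methyl-3-oxopropyl]zinc | COC(=O)[C@H](C)C[Zn]Br
F3 | step 12 | methyl (2R,6R)-2,6-dimethyl-4-methylidene-14-phenyltetradec-13-ynoate | COC(=O)[C@H](C)CC(=C)C[C@H](C)CCCCCCC#Cc1ccccc1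
F4 | step 12 | methyl (4R,8R)-4,8-dimethyl-6-methylidene-3-oxo-16-phenylhexadec-15-ynoate | COC(=O)CC(=O)[C@H](C)CC(=C)C[C@H](C)CCCCCCC#Cc1ccccc1
F5 | step 12 | methyl (4R,6S,8R)-4,6,8-trimethyl-3-oxo-16-phenyl-6-[(triethylsilyl)peroxy]hexadec-15-ynoate | COC(=O)CC(=O)[C@H](C)C[C@@](C)(OO[Si](CC)(CC)CC)C[C@H](C)CCCCCCC#Cc1ccccc1
F6 | step 13 | methyl 2-[(1R,2S,4R)-1-hydroxy-2,4-dimethyl-2-[(2R,9Z)-2-methyl-10-phenyldec-9-en-1-yl]cyclobutyl]acetate | COC(=O)C[C@@]1(O)[C@H](C)C[C@]1(C)C[C@H](C)CCCCCC/C=C\c2ccccc2
F7 | step 13 | methyl (4R,6S,8R,15Z)-6-hydroperoxy-4,6,8-trimethyl-3-oxo-16-phenylhexadec-15-enoate | COC(=O)CC(=O)[C@H](C)C[C@@](C)(OO)C[C@H](C)CCCCCC/C=C\c1ccccc1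
F8 | step 9 | (4S)-2,4-dimethyl-2-[(2R)-2-methyl-10-phenyldec-9-yn-1-yl]cyclobutan-1-one (both C2 epimers) | O=C1[C@@H](C)CC1(C)C[C@H](C)CCCCCCC#Cc1ccccc1
F9 | step 9 | methyl 2-[(4S)-1-hydroxy-2,4-dimethyl-2-[(2R)-2-methyl-10-phenyldec-9-yn-1-yl]cyclobutyl]acetate (C1 and C2 epimers) | COC(=O)CC1(O)[C@@H](C)CC1(C)C[C@H](C)CCCCCCC#Cc1ccccc1
F10 | step 9 | methyl 2-[(3R,4S,6R)-3-hydroxy-4,6-dimethyl-6-[(2R)-2-methyl-10-phenyldec-9-yn-1-yl]-1,2-dioxan-3-yl]acetate | COC(=O)C[C@@]1(O)OO[C@](C)(C[C@H](C)CCCCCCC#Cc2ccccc2)C[C@@H]1C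
F11 | step 9 | methyl 2-[(3R,4S,6S)-3-hydroxy-4,6-dimethyl-6-[(2R)-2-methyl-10-phenyldec-9-yn-1-yl]-1,2-dioxan-3-yl]acetate | COC(=O)C[C@@]1(O)OO[C@@](C)(C[C@H](C)CCCCCCC#Cc2ccccc2)C[C@@H]1C
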